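## Analysis of the target

Penicanesin D (17) consists of two rings joined by one methylene bridge: ring A, a pentasubstituted benzene, and ring B, a 4-hydroxy-2H-pyran-2-one. Counting ring A from the bridge carbon, C1 carries the CH2 bridge, C2 the acetyl group, C3 and C4 free hydroxyls, C5 the methoxy group and C6 the only ring hydrogen; ring B carries the bridge on C3 and an (S)-2-hydroxypropyl chain on C6. The carbinol carbon of that chain is the only stereocentre. It has no partner to relate to, so it only has to be brought in enantiopure and kept from elimination, since it lies β to C6 of the pyranone and could dehydrate to a conjugated propenyl pyranone. The other sensitive groups are the catechol (air, base, oxidants), the methyl ketone (more acidic than an ester) and the 4-hydroxypyranone (a vinylogous acid and a lactone). Two things make the synthesis hard. The acetyl group must go to C2 without ambiguity, although a ring A precursor with three differentiated oxygens has two open positions of nearly equal reactivity. The 3,6-disubstituted hydroxypyranone must also be closed under conditions that the carbinol and its protecting groups survive. The strategy rests on the O1–C6 bond of ring B: the ring oxygen is bonded to the carbon that bears the CH2–CH(OH)–CH3 chain, so C5, C6 and the chain are the five carbons of (S)-pent-4-yn-2-ol (9), and C2–C3–C4 are a β-keto ester whose α-carbon already holds the bridge.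

## Retrosynthetic reasoning

**17 from 16.** Only protecting groups are removed. The carbinol is masked as a silyl ether and the catechol as an isopropylidene ketal. Both resist base, hydride, palladium, a periodinane oxidant and gold, and both fall to aqueous acid in one operation.

**16 from 15 (key disconnection).** The O1–C6 bond of ring B is cut. This opens the ring to a linear tert-butyl 3-oxoalk-4-ynoate (15) in which every carbon of ring B is already present at the right oxidation level. The cut is made here because the bond is a C–O bond next to no stereocentre, and because its formation needs only a π-acid. The forward reaction must make the ester carbonyl oxygen add to the alkyne carbon remote from the ketone in a 6-endo sense and then expel the tert-butyl group as the alkene.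

**15 from 14, and 14 from 8 and 12.** The C3–C4 bond of ring B (C2–C3 of the chain of 15) is cut next. It divides the molecule into an ester that holds all of ring A (8) and an ynal that holds the stereocentre (12). Forward, the ester enolate adds to the aldehyde and the resulting carbinol 14 is oxidised. Acylation of a malonic half ester by an activated alkynoic acid was considered for the same bond and set aside: the half ester is hard to reach with this arene, and activated 2-alkynoic acids are prone to conjugate addition of their own leaving group. The aldol needs a lithium amide base, which would deprotonate an aryl methyl ketone before the ester. The ketone is therefore carried through this step as its carbinol (8), whose alkoxide is inert. The oxidation that makes the ynone also restores the acetyl group, so the detour costs one step.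

**12 from 10 and 9.** The aldehyde carbon is attached to the terminal alkyne carbon of 10 by C-formylation of its acetylide. 10 is the silyl ether of chiral-pool alkynol 9, so the stereocentre is bought and not made.

**8 from 7, and 7 from 4 and 5.** After the ketone of 7 is taken to the carbinol, the bond between ring A and the bridge carbon is cut. A Negishi coupling of aryl bromide 4 with zinc homoenolate 6, made from 5, delivers the bridge carbon, the future C3 of ring B and the tert-butyl ester in one step. The tert-butyl group that the key step needs is thus in place without an ester exchange, and no benzylic halide or ortho-acetyl benzaldehyde has to be handled.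

**4 from 3, 2 and 1.** In an arene whose catechol and methoxy group are already differentiated, each open ring position is ortho to one oxygen and para to another, so an acylation would have no reason to choose. The order is therefore reversed. Arene 1 has a mirror plane, its two free positions are equivalent, and Friedel–Crafts acetylation can give only 2. The new ketone then directs a boron Lewis acid to cleave the adjacent methoxy group and, through the resulting boron aryloxide, the next one. This gives catechol 3 with the remote methoxy group intact, and ketalisation gives 4. The bromine of 1 marks the carbon that will hold the bridge.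

## Alternatives that were turned down

**Alternative 1:** Ring A is built by a formal [3+3] cyclocondensation that forms C4–C5 and C1–C2. TiCl4 would join the bis(silyl enol ether) A2 with the ketene-acetal enone A3. The terminal carbon of A2 adds to the acetal carbon of A3, its central carbon condenses with the ketone, and aromatisation gives the arylpropanoate A1.
- For: every substituent of ring A is placed by connectivity, and the two catechol oxygens emerge differentiated (one benzylated, one free). The chosen route does not offer that differentiation; it needs none, and gets the same regiochemical certainty from the symmetry of 1 and chelation in 2.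
- Against: A2 requires double enolisation of an unsymmetrical α-alkoxy 1,3-diketone towards the alkoxymethyl side and not the methyl side. A3 is a hydrolysis-prone ketene acetal, and a strong Lewis acid meets a benzyl ether.
- Comparison: A1 is only at the stage of 7, which the chosen route reaches in four steps from a commercial arene. A1 would still need debenzylation, ketal protection and a methyl to tert-butyl ester exchange before any ring B chemistry, so it is longer and leaves the ring B problem untouched.

**Alternative 2:** Ring A is built by a Diels–Alder reaction that forms C6–C1 and C2–C3. The tetraoxygenated silyl ketene acetal diene A5 would add to the ynone A6. The CH2 terminus of A5 bonds to the β-carbon of the ynone, and loss of methanol aromatises the adduct to the arylmethylmalonate A4.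
- For: the regiochemistry is polarity-matched, the acetyl group arrives without a Friedel–Crafts step, and the bridge carbon comes with a malonate that could feed a decarboxylative acylation. On certainty of acetyl placement it is as strong as the chosen route.
- Against: A5 needs a multistep preparation and is moisture-sensitive. A6 has an acidic malonate C–H close to a Michael-accepting ynone. A4 is a dimethyl malonate, and its conversion into a mono-tert-butyl half ester is not direct. The acylation that would follow needs an activated 2-alkynoic acid, with its conjugate-addition problem.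
- Comparison: both fragments must be made and several steps follow A4, so the count exceeds that of the chosen route, which buys ring A and spends its steps on ring B.

**Alternative 3:** Ring B is built from two fragments by forming C4–C5 and O1–C2. The malonyl dichloride A8 would C-acylate the terminal carbon of the (S)-configured enol silane A9, and the enol oxygen would then close the lactone to give pyranone A7.
- For: it is the most convergent way to ring B, with two bonds in one step and no gold and no redox adjustment. On step count at the ring-forming stage it is stronger than the chosen aldol, oxidation and cyclisation sequence.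
- Against: A8 presupposes the arylmethylmalonic acid of this arene, which is not within easy reach. Its acid chloride must be made next to an enolisable acetyl group and an acid-labile ketal. Monosubstituted malonyl chlorides lose HCl to give chlorocarbonyl ketenes, and the ring closure releases two equivalents of HCl onto a silyl ether and a ketal. A9 must be made by kinetic enolisation of a β-silyloxy methyl ketone, which can eliminate the silyloxy group and with it the only stereocentre.
- Comparison: the chosen route closes ring B under nearly neutral conditions, and its carbinol is never β to an enolisable carbonyl.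

Key step: step 10

Remark on the chemistry: the carbinol centre made in step 5 and the centres at C2 and C3 of 14 (C2 of 15) are formed without control and carried as mixtures, because all of them become trigonal again by step 10. Compounds 1, 5 and 9 are taken as commercial.

## Route

Step 1
Reactants: 1 5-bromo-1,2,3-trimethoxybenzene
Product: 2 1-(6-bromo-2,3,4-trimethoxyphenyl)ethan-1-one
Conditions: AcCl (1.2 equiv), AlCl3 (1.3 equiv), CH2Cl2, 0 °C
Reagents that add atoms: acetyl chloride, CC(=O)Cl
Why: Friedel–Crafts acylation; the mirror plane of 1 makes its two free positions equivalent, and each is ortho to one methoxy group and para to another, so only 2 can form. Any partial loss of the methoxy group next to the new ketone is harmless because step 2 removes that group anyway.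

Step 2
Reactants: 2 1-(6-bromo-2,3,4-trimethoxyphenyl)ethan-1-one
Product: 3 1-(6-bromo-2,3-dihydroxy-4-methoxyphenyl)ethan-1-one
Conditions: BCl3 (3 equiv), CH2Cl2, -78 °C to rt; aqueous work-up
Reagents that add atoms: none
Why: Chelation-controlled Lewis-acid ether cleavage; boron bound to the ketone oxygen cleaves the adjacent methoxy group, and the resulting aryloxyboron chloride cleaves the next one by closing a five-membered catechol borate. The methoxy group para to the ketone has no such assistance and should remain, and the aryl bromide is inert.

Step 3
Reactants: 3 1-(6-bromo-2,3-dihydroxy-4-methoxyphenyl)ethan-1-one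
Product: 4 1-(5-bromo-7-methoxy-2,2-dimethyl-1,3-benzodioxol-4-yl)ethan-1-one
Conditions: 2,2-dimethoxypropane, TsOH·H2O (cat.), toluene, reflux, MeOH removed over 4 Å sieves
Reagents that add atoms: 2,2-dimethoxypropane, COC(C)(C)OC
Why: Acid-catalysed transketalisation driven by removal of methanol closes the five-membered dioxole. The ketal shields the catechol from the base and the oxidant of later steps and is removable by acid at the end.

Step 4
Reactants: 4 1-(5-bromo-7-methoxy-2,2-dimethyl-1,3-benzodioxol-4-yl)ethan-1-one; 5 tert-butyl 3-bromopropanoate
Product: 7 tert-butyl 3-(4-acetyl-7-methoxy-2,2-dimethyl-1,3-benzodioxol-5-yl)propanoate, via zinc homoenolate 6 (not isolated)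
Conditions: 5, Zn dust (activated by BrCH2CH2Br and Me3SiCl), LiCl, THF, 40 °C; then 4, Pd(OAc)2 (3 mol%), SPhos (6 mol%), THF, 50 °C
Reagents that add atoms: zinc, [Zn] (held only in intermediate 6)
Why: Negishi sp2–sp3 cross-coupling; the zinc homoenolate tolerates its own ester and the aryl ketone, and the ortho acyl group assists oxidative addition to zerovalent palladium. The bulky biarylphosphine favours reductive elimination over β-hydride elimination.

Step 5
Reactants: 7 tert-butyl 3-(4-acetyl-7-methoxy-2,2-dimethyl-1,3-benzodioxol-5-yl)propanoate
Product: 8 tert-butyl 3-[4-(1-hydroxyethyl)-7-methoxy-2,2-dimethyl-1,3-benzodioxol-5-yl]propanoate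
Conditions: NaBH4, MeOH, 0 °C to rt
Reagents that add atoms: none
Why: Hydride reduction of the aryl ketone removes the acidic acetyl protons before the enolate step, and the tert-butyl ester is not touched. The new carbinol centre forms without control, which does not matter because step 9 oxidises it back.

Step 6
Reactants: 9 (S)-pent-4-yn-2-ol
Product: 10 (S)-tert-butyldimethyl(pent-4-yn-2-yloxy)silane
Conditions: TBSCl, imidazole, CH2Cl2, 0 °C to rt
Reagents that add atoms: tert-butyldimethylsilyl chloride, CC(C)(C)[Si](C)(C)Cl
Why: Standard silylation of a secondary alcohol. The silyl ether keeps the carbinol oxygen from adding to the alkyne in step 10, and the stereocentre is not involved.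

Step 7
Reactants: 10 (S)-tert-butyldimethyl(pent-4-yn-2-yloxy)silane
Product: 12 (5S)-5-[(tert-butyldimethylsilyl)oxy]hex-2-ynal, via lithium acetylide 11 (not isolated)
Conditions: n-BuLi, THF, -78 °C; DMF, -78 to 0 °C; poured into cold aq. KH2PO4
Reagents that add atoms: N,N-dimethylformamide, CN(C)C=O; n-butyllithium, [Li]CCCC (lithium held only in intermediate 11)
Why: Deprotonation of the terminal alkyne and C-formylation of the acetylide by the formamide. The inverse quench into phosphate buffer releases the ynal without addition of the liberated amine to the triple bond.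

Step 8
Reactants: 8 tert-butyl 3-[4-(1-hydroxyethyl)-7-methoxy-2,2-dimethyl-1,3-benzodioxol-5-yl]propanoate; 12 (5S)-5-[(tert-butyldimethylsilyl)oxy]hex-2-ynal
Product: 14 tert-butyl (7S)-7-[(tert-butyldimethylsilyl)oxy]-3-hydroxy-2-{[4-(1-hydroxyethyl)-7-methoxy-2,2-dimethyl-1,3-benzodioxol-5-yl]methyl}oct-4-ynoate, via dilithium alkoxide-enolate 13 (not isolated)
Conditions: LDA (2.2 equiv), THF, -78 °C; then 12 (1.2 equiv), -78 °C; sat. aq. NH4Cl
Reagents that add atoms: lithium diisopropylamide, [Li]N(C(C)C)C(C)C (lithium held only in intermediate 13)
Why: Aldol addition of a lithium ester enolate to an ynal; the first equivalent of base makes the inert alkoxide, the second the enolate, which adds 1,2 to the aldehyde at low temperature. The new centres at C2 and C3 form without control and are erased in steps 9 and 10.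

Step 9
Reactants: 14 tert-butyl (7S)-7-[(tert-butyldimethylsilyl)oxy]-3-hydroxy-2-{[4-(1-hydroxyethyl)-7-methoxy-2,2-dimethyl-1,3-benzodioxol-5-yl]methyl}oct-4-ynoate
Product: 15 tert-butyl (7S)-2-[(4-acetyl-7-methoxy-2,2-dimethyl-1,3-benzodioxol-5-yl)methyl]-7-[(tert-butyldimethylsilyl)oxy]-3-oxooct-4-ynoate
Conditions: Dess–Martin periodinane (2.6 equiv), NaHCO3, CH2Cl2, 0 °C to rt
Reagents that add atoms: none
Why: Dess–Martin oxidation of both secondary alcohols in one operation; the benzylic carbinol returns to the acetyl group and the propargylic β-hydroxy ester becomes the ynone β-keto ester. The bicarbonate buffer protects the silyl ether and the ketal from the acetic acid released.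

Step 10
Reactants: 15 tert-butyl (7S)-2-[(4-acetyl-7-methoxy-2,2-dimethyl-1,3-benzodioxol-5-yl)methyl]-7-[(tert-butyldimethylsilyl)oxy]-3-oxooct-4-ynoate
Product: 16 3-[(4-acetyl-7-methoxy-2,2-dimethyl-1,3-benzodioxol-5-yl)methyl]-6-[(2S)-2-[(tert-butyldimethylsilyl)oxy]propyl]-4-hydroxy-2H-pyran-2-one
Conditions: Ph3PAuNTf2 (5 mol%), MeNO2/AcOH (4:1), rt
Reagents that add atoms: none
Why: Cationic monovalent gold binds the C4≡C5 triple bond of the ynone, and the carbonyl oxygen of the tert-butyl ester adds anti to the metal at C5, the alkyne carbon remote from the ketone, which forms the O1–C6 bond of ring B in a 6-endo-dig closure. The resulting 2-tert-butoxy oxocarbenium vinylgold species loses the tert-butyl group as isobutene, acetic acid cleaves the C–Au bond at the future C5 of the ring, and the pyran-2,4-dione tautomerises to the 4-hydroxy-2-pyranone. The closest known reaction type is the gold-catalysed cyclisation of tert-butyl 3-oxoalk-4-ynoates, including α-substituted ones, to 6-substituted 4-hydroxy-2-pyranones. No stereocentre is formed, and the C2 epimers of 15 converge because that carbon becomes trigonal. The step needs 6-endo over 5-exo closure; the polarisation of the ynone secures it, since the gold complex carries its positive character on the carbon β to the ketone. The silyl ether keeps the carbinol oxygen from competing for the alkyne, the aryl ketone oxygen is too far away to close a ring, and C–H addition by ring A should be slower than attack by the chelating ester oxygen. The weakly acidic medium leaves the silyl ether, the ketal and the (S)-centre two atoms from the alkyne untouched.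

Step 11
Reactants: 16 3-[(4-acetyl-7-methoxy-2,2-dimethyl-1,3-benzodioxol-5-yl)methyl]-6-[(2S)-2-[(tert-butyldimethylsilyl)oxy]propyl]-4-hydroxy-2H-pyran-2-one
Product: 17 penicanesin D, 3-[(2-acetyl-3,4-dihydroxy-5-methoxyphenyl)methyl]-4-hydroxy-6-[(2S)-2-hydroxypropyl]-2H-pyran-2-one
Conditions: TFA/H2O (9:1), 0 °C to rt; then MeOH, aq. NaHCO3, 0 °C, under argon (cleaves any trifluoroacetate)
Reagents that add atoms: none
Why: Brønsted-acid hydrolysis removes the secondary silyl ether and the catechol isopropylidene ketal in one operation. The pyranone, the aryl ketone and the carbinol centre, which cannot ionise easily, should survive aqueous acid at room temperature.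

## Compound list

1 | 5-bromo-1,2,3-trimethoxybenzene | COc1cc(Br)cc(OC)c1OC | starting material
2 | 1-(6-bromo-2,3,4-trimethoxyphenyl)ethan-1-one | COc1cc(Br)c(C(C)=O)c(OC)c1OC | intermediate
3 | 1-(6-bromo-2,3-dihydroxy-4-methoxyphenyl)ethan-1-one | COc1cc(Br)c(C(C)=O)c(O)c1O | intermediate
4 | 1-(5-bromo-7-methoxy-2,2-dimethyl-1,3-benzodioxol-4-yl)ethan-1-one | COc1cc(Br)c(C(C)=O)c2OC(C)(C)Oc12 | intermediate
5 | tert-butyl 3-bromopropanoate | CC(C)(C)OC(=O)CCBr | starting material
6 | (3-tert-butoxy-3-oxopropyl)zinc bromide (formed in situ) | CC(C)(C)OC(=O)CC[Zn]Br | intermediate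
7 | tert-butyl 3-(4-acetyl-7-methoxy-2,2-dimethyl-1,3-benzodioxol-5-yl)propanoate | COc1cc(CCC(=O)OC(C)(C)C)c(C(C)=O)c2OC(C)(C)Oc12 | intermediate
8 | tert-butyl 3-[4-(1-hydroxyethyl)-7-methoxy-2,2-dimethyl-1,3-benzodioxol-5-yl]propanoate (both configurations at the carbinol carbon) | COc1cc(CCC(=O)OC(C)(C)C)c(C(C)O)c2OC(C)(C)Oc12 | intermediate
9 | (S)-pent-4-yn-2-ol | C#CC[C@H](C)O | starting material
10 | (S)-tert-butyldimethyl(pent-4-yn-2-yloxy)silane | C#CC[C@H](C)O[Si](C)(C)C(C)(C)C | intermediate
11 | [(4S)-4-[(tert-butyldimethylsilyl)oxy]pent-1-yn-1-yl]lithium (formed in situ) | [Li]C#CC[C@H](C)O[Si](C)(C)C(C)(C)C | intermediate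
12 | (5S)-5-[(tert-butyldimethylsilyl)oxy]hex-2-ynal | O=CC#CC[C@H](C)O[Si](C)(C)C(C)(C)C | intermediate
13 | dilithium alkoxide–ester enolate of 8 (formed in situ) | COc1cc(CC=C(O[Li])OC(C)(C)C)c(C(C)O[Li])c2OC(C)(C)Oc12 | intermediate
14 | tert-butyl (7S)-7-[(tert-butyldimethylsilyl)oxy]-3-hydroxy-2-{[4-(1-hydroxyethyl)-7-methoxy-2,2-dimethyl-1,3-benzodioxol-5-yl]methyl}oct-4-ynoate (mixture at C2, C3 and the benzylic carbinol) | COc1cc(CC(C(=O)OC(C)(C)C)C(O)C#CC[C@H](C)O[Si](C)(C)C(C)(C)C)c(C(C)O)c2OC(C)(C)Oc12 | intermediate
15 | tert-butyl (7S)-2-[(4-acetyl-7-methoxy-2,2-dimethyl-1,3-benzodioxol-5-yl)methyl]-7-[(tert-butyldimethylsilyl)oxy]-3-oxooct-4-ynoate (C2 epimers) | COc1cc(CC(C(=O)OC(C)(C)C)C(=O)C#CC[C@H](C)O[Si](C)(C)C(C)(C)C)c(C(C)=O)c2OC(C)(C)Oc12 | intermediate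
16 | 3-[(4-acetyl-7-methoxy-2,2-dimethyl-1,3-benzodioxol-5-yl)methyl]-6-[(2S)-2-[(tert-butyldimethylsilyl)oxy]propyl]-4-hydroxy-2H-pyran-2-one | COc1cc(Cc2c(O)cc(C[C@H](C)O[Si](C)(C)C(C)(C)C)oc2=O)c(C(C)=O)c2OC(C)(C)Oc12 | intermediate
17 | penicanesin D, 3-[(2-acetyl-3,4-dihydroxy-5-methoxyphenyl)methyl]-4-hydroxy-6-[(2S)-2-hydroxypropyl]-2H-pyran-2-one | COc1cc(Cc2c(O)cc(C[C@H](C)O)oc2=O)c(C(C)=O)c(O)c1O | target

## Step count and uncertain steps

Total: 11 steps. Longest linear sequence: 9 steps (steps 1–5 and 8–11, from 1); the alkyne branch adds steps 6 and 7.

**Step 10 (key step).** The most likely failure is diversion of the gold-activated ynone: water may add to give a 1,3-diketone, or the enolised β-dicarbonyl may sequester the catalyst so that protodeauration stalls. The tert-butyl group may also be lost early, followed by decarboxylation, or the free C–H of ring A may add to the alkyne. The fallback closes the same ring through the other C–O bond. Setting out from 15, diethylamine is added in conjugate fashion to the ynone to give the enaminone tert-butyl (7S)-2-[(4-acetyl-7-methoxy-2,2-dimethyl-1,3-benzodioxol-5-yl)methyl]-7-[(tert-butyldimethylsilyl)oxy]-5-(diethylamino)-3-oxooct-4-enoate F1. Mild aqueous acetic acid hydrolyses it to the 3,5-diketo ester tert-butyl (7S)-2-[(4-acetyl-7-methoxy-2,2-dimethyl-1,3-benzodioxol-5-yl)methyl]-7-[(tert-butyldimethylsilyl)oxy]-3,5-dioxooctanoate F2. Heating F2 in toluene expels tert-butanol to give an acylketene, which the C5 enol oxygen traps to form the lactone, and the route is rejoined at 16.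

**Step 8.** Enolisation next to a lithium alkoxide may be incomplete because of mixed aggregation, and the alkoxide may add reversibly or in conjugate fashion to the ynal, so that conversion stalls. Fallback from 8: the carbinol is silylated with triethylsilyl chloride to give tert-butyl 3-{7-methoxy-2,2-dimethyl-4-[1-(triethylsilyloxy)ethyl]-1,3-benzodioxol-5-yl}propanoate F3. Its ordinary mono-enolate is added to 12 to give tert-butyl (7S)-7-[(tert-butyldimethylsilyl)oxy]-3-hydroxy-2-({7-methoxy-2,2-dimethyl-4-[1-(triethylsilyloxy)ethyl]-1,3-benzodioxol-5-yl}methyl)oct-4-ynoate F4. The triethylsilyl ether is then cleaved selectively with AcOH/THF/H2O, which leaves the bulkier silyl ether, and the route is rejoined at 14.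

**Step 9.** The excess oxidant needed for the hindered benzylic carbinol may over-oxidise the doubly activated C2 of the new β-keto ester, and the ynone may degrade during a long reaction. The fallback forms the C2–C3 bond at the ketone oxidation level. Acetylide 11, made from 10, is acylated with N-methoxy-N-methylcarbamoyl chloride to give (5S)-5-[(tert-butyldimethylsilyl)oxy]-N-methoxy-N-methylhex-2-ynamide F5. Dianion 13, made from 8, is acylated by F5 to give tert-butyl (7S)-7-[(tert-butyldimethylsilyl)oxy]-2-{[4-(1-hydroxyethyl)-7-methoxy-2,2-dimethyl-1,3-benzodioxol-5-yl]methyl}-3-oxooct-4-ynoate F6. Only the benzylic alcohol of F6 is then oxidised, with MnO2 in CH2Cl2, and the route is rejoined at 15.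

**Step 4.** Zinc insertion into the β-bromo ester may be sluggish or give protodezincation, and the hindered aryl bromide may undergo reduction in place of coupling. Fallback from 4: a Heck reaction with tert-butyl acrylate (Pd(OAc)2, P(o-tol)3, Et3N, DMF, 100 °C) gives tert-butyl (2E)-3-(4-acetyl-7-methoxy-2,2-dimethyl-1,3-benzodioxol-5-yl)prop-2-enoate F7. Hydrogenation of the alkene (H2, palladium on carbon, EtOAc) leads back to 7.

**Step 11.** The ketal of an electron-poor, ketone-flanked catechol may hydrolyse slowly. Longer exposure to strong acid then risks trifluoroacetylation or dehydration of the carbinol and closure of the pyranone hydroxyl onto the ketone. The fallback is in two stages. From 16, HF·pyridine in THF removes the silyl ether to give 3-[(4-acetyl-7-methoxy-2,2-dimethyl-1,3-benzodioxol-5-yl)methyl]-4-hydroxy-6-[(2S)-2-hydroxypropyl]-2H-pyran-2-one F8. BCl3 in CH2Cl2 at low temperature then opens the ketal by chelation to the acetyl oxygen, as in step 2, and aqueous work-up gives 17.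

## Further compounds

F1 | step 10 | tert-butyl (7S)-2-[(4-acetyl-7-methoxy-2,2-dimethyl-1,3-benzodioxol-5-yl)methyl]-7-[(tert-butyldimethylsilyl)oxy]-5-(diethylamino)-3-oxooct-4-enoate | COc1cc(CC(C(=O)OC(C)(C)C)C(=O)C=C(C[C@H](C)O[Si](C)(C)C(C)(C)C)N(CC)CC)c(C(C)=O)c2OC(C)(C)Oc12
F2 | step 10 | tert-butyl (7S)-2-[(4-acetyl-7-methoxy-2,2-dimethyl-1,3-benzodioxol-5-yl)methyl]-7-[(tert-butyldimethylsilyl)oxy]-3,5-dioxooctanoate | COc1cc(CC(C(=O)OC(C)(C)C)C(=O)CC(=O)C[C@H](C)O[Si](C)(C)C(C)(C)C)c(C(C)=O)c2OC(C)(C)Oc12
F3 | step 8 | tert-butyl 3-{7-methoxy-2,2-dimethyl-4-[1-(triethylsilyloxy)ethyl]-1,3-benzodioxol-5-yl}propanoate | COc1cc(CCC(=O)OC(C)(C)C)c(C(C)O[Si](CC)(CC)CC)c2OC(C)(C)Oc12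
F4 | step 8 | tert-butyl (7S)-7-[(tert-butyldimethylsilyl)oxy]-3-hydroxy-2-({7-methoxy-2,2-dimethyl-4-[1-(triethylsilyloxy)ethyl]-1,3-benzodioxol-5-yl}methyl)oct-4-ynoate | COc1cc(CC(C(=O)OC(C)(C)C)C(O)C#CC[C@H](C)O[Si](C)(C)C(C)(C)C)c(C(C)O[Si](CC)(CC)CC)c2OC(C)(C)Oc12
F5 | step 9 | (5S)-5-[(tert-butyldimethylsilyl)oxy]-N-methoxy-N-methylhex-2-ynamide | CON(C)C(=O)C#CC[C@H](C)O[Si](C)(C)C(C)(C)C
F6 | step 9 | tert-butyl (7S)-7-[(tert-butyldimethylsilyl)oxy]-2-{[4-(1-hydroxyethyl)-7-methoxy-2,2-dimethyl-1,3-benzodioxol-5-yl]methyl}-3-oxooct-4-ynoate | COc1cc(CC(C(=O)OC(C)(C)C)C(=O)C#CC[C@H](C)O[Si](C)(C)C(C)(C)C)c(C(C)O)c2OC(C)(C)Oc12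
F7 | step 4 | tert-butyl (2E)-3-(4-acetyl-7-methoxy-2,2-dimethyl-1,3-benzodioxol-5-yl)prop-2-enoate | COc1cc(/C=C/C(=O)OC(C)(C)C)c(C(C)=O)c2OC(C)(C)Oc12
F8 | step 11 | 3-[(4-acetyl-7-methoxy-2,2-dimethyl-1,3-benzodioxol-5-yl)methyl]-4-hydroxy-6-[(2S)-2-hydroxypropyl]-2H-pyran-2-one | COc1cc(Cc2c(O)cc(C[C@H](C)O)oc2=O)c(C(C)=O)c2OC(C)(C)Oc12
A1 | alternative 1 | methyl 3-[2-acetyl-4-(benzyloxy)-3-hydroxy-5-methoxyphenyl]propanoate | COc1cc(CCC(=O)OC)c(C(C)=O)c(O)c1OCc1ccccc1
A2 | alternative 1 | 1-(benzyloxy)-2,4-bis(trimethylsilyloxy)penta-1,3-diene | CC(O[Si](C)(C)C)=CC(O[Si](C)(C)C)=COCc1ccccc1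
A3 | alternative 1 | methyl 6,6-dimethoxy-4-oxohex-5-enoate | COC(=O)CCC(=O)C=C(OC)OC
A4 | alternative 2 | dimethyl 2-{[2-acetyl-4-(benzyloxy)-3-hydroxy-5-methoxyphenyl]methyl}propanedioate | COc1cc(CC(C(=O)OC)C(=O)OC)c(C(C)=O)c(O)c1OCc1ccccc1
A5 | alternative 2 | 2-(benzyloxy)-1,3-dimethoxy-1-(trimethylsilyloxy)buta-1,3-diene | C=C(OC)C(OCc1ccccc1)=C(OC)O[Si](C)(C)C
A6 | alternative 2 | dimethyl 2-(4-oxopent-2-yn-1-yl)propanedioate | CC(=O)C#CCC(C(=O)OC)C(=O)OC
A7 | alternative 3 | 3-[(4-acetyl-7-methoxy-2,2-dimethyl-1,3-benzodioxol-5-yl)methyl]-6-[(2S)-2-(tert-butyldiphenylsilyloxy)propyl]-4-hydroxy-2H-pyran-2-one | COc1cc(Cc2c(O)cc(C[C@H](C)O[Si](c3ccccc3)(c3ccccc3)C(C)(C)C)oc2=O)c(C(C)=O)c2OC(C)(C)Oc12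
A8 | alternative 3 | 2-[(4-acetyl-7-methoxy-2,2-dimethyl-1,3-benzodioxol-5-yl)methyl]propanedioyl dichloride | COc1cc(CC(C(Cl)=O)C(Cl)=O)c(C(C)=O)c2OC(C)(C)Oc12
A9 | alternative 3 | (4S)-4-(tert-butyldiphenylsilyloxy)-2-(trimethylsilyloxy)pent-1-ene | C=C(O[Si](C)(C)C)C[C@H](C)O[Si](c1ccccc1)(c1ccccc1)C(C)(C)C
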